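The electrophile gone from the epsilon flask cannot all be target: 42.0% has left by 25.0 min, and the target reads 11%. So this note for the bench reckons the loss of electrophile without asking where it went.

| setting | epsilon | Sunday's | Friday's | Saturday's |
|---|---|---|---|---|
| electrophile | 48 mM | 48 mM | 48 mM | 48 mM |
| nucleophile | 0.80 equiv | 1.20 equiv | 1.20 equiv | 1.20 equiv |
| free base | 1.2 equiv | 1.20 equiv | 1.60 equiv | 2.00 equiv |
| protic impurity | 9.6 mM | 9.60 mM | 9.60 mM | 9.60 mM |
| scavenger | 1.2 equiv | 1.20 equiv | 1.20 equiv | 1.20 equiv |
| remark | run made earlier |  |  |  |
| time |  | 2.0 h | 2.0 h | 2.0 h |

- epsilon (time / min: electrophile / %, target / %): 5.00: 93, 6; 10.0: 78, 9; 15.0: 66, 10; 20.0: 64, 10; 25.0: 58, 11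

(scatter of a reading: 2 percentage points)

- what was read earlier has a scatter of 2 percentage points, one standard deviation
- no earlier run changes the charge of free base; that part of a forecast is a guess

- part of the electrophile that has reacted at the end, Sunday's
- part of the electrophile that has reacted at the end, Friday's
- part of the electrophile that has reacted at the end, Saturday's
- what raising the equivalents of free base from its lowest to its highest value here does to the part of the electrophile that has reacted (changes below 5 percentage points count as none) (it rises / it falls / no change)

I assume that each electrophile lost costs one nucleophile and that the loss follows the nucleophile present. In the epsilon run the nucleophile then averages 0.590 equiv. That gives 0.0369 /min for the pull, the fraction of electrophile lost per minute per equivalent of nucleophile (a pseudo-first-order constant per equivalent). It is a reading and carries the scatter.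

For Sunday's flask, holding 1.20 equiv of nucleophile for 2.0 h gives 99.5% reacted. But then the nucleophile averages 0.702 equiv, so I go round once more and get 95.6% reacted, with 20.4% of the nucleophile left. The pull holds no free base, so I expect the same on Friday's and Saturday's flasks. That part is a guess, since no earlier run changes the base. Leave the base alone.

The forecast says 89%, 91% and 92%, no change, because “more base should add little”. Its Sunday's figure stands below mine.

The flasks give 93.1%, 93.1% and 93.1%: no change, a change of 0.02 percentage points.

    electrophile + nucleophile → acid set free + target (k = 0.00910 /M/s)
    protic impurity + free base → quenched reagent (k = 0.00480 /M/s)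
    nucleophile + acid set free ⇌ protonated nucleophile, settled at all times (K = 1.30 × 10⁵ /M)
    electrophile + target → side product (k = 0.0400 /M/s)
    nucleophile + acid set free ⇌ idle adduct, settled at all times (K = 1500 /M)
    acid set free + free base ⇌ salt of the base (K = 53000 /M, k = 0.0420 /M/s)
    acid set free + scavenger → scavenged by-product (k = 0.560 /M/s)

In Saturday's flask at 2.00 h, the electrophile's half-life by its loss with target to side product is 1.3 h, shorter than the 1.8 h by the making of target; side product holds 85.3% of the electrophile charged, target 7.83%. On Sunday's flask the pull leaves 4.46% of the electrophile where the flask has 6.9%, and 20.4% of the nucleophile where the flask has 20% of it unbound, beside 21.6 mM of protonated nucleophile. A flask like Saturday's with 12 mM of electrophile, at the same equivalents, holds its nucleophile at a quarter of Saturday's concentration, and I assume the pull shrinks with it: the rounds give 73.5%, then 60.2% reacted. The computed flask gives 62.4%.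

The earlier runs and the new flask were generated by integration for an exercise, noise included.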